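Everything rests on disconnecting the ε-ring (C1′–C6′) between C5′ and C6′. C6′ is the sp3 centre of the skipped diene C4′=C5′–C6′–C7′=C8′ and sits next to the quaternary C1′, which makes it the retron of an allyl–alkenyl coupling. A palladium-catalysed intramolecular Stille-type coupling of an acyclic precursor, a (Z)-alkenylstannane tethered through C1′ to an (S)-configured dienyl carbonate, closes the ring, sets C6′ by stereospecific inversion and installs the complete C15 side chain in one operation. C10-dialdehyde then extends the unit to a C25 phosphonium salt, which is joined by Wittig olefination at C11=C12 to a C15 oxo-enal that already carries the 8-ketone and the 19-laurate.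

Key step: step 11

Remark: carotenoid numbering (C1–C20, primed locants for the ε-half) is used for positions; compounds 11, 22, 27 and 31 are taken as purchasable.

Step 1
Reactants: 1 methyl 3,3-dimethylpent-4-enoate
Product: 2 N-methoxy-N,3,3-trimethylpent-4-enamide
Conditions: MeNH(OMe)·HCl, i-PrMgCl, THF, −20 to 0 °C
Reagents that add atoms: N,O-dimethylhydroxylamine hydrochloride, CNOC.Cl
Why: Magnesium-amide aminolysis of an unhindered methyl ester (Weinreb amide formation) is reliable and leaves the neopentyl vinyl group untouched.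

Step 2
Reactants: 2 N-methoxy-N,3,3-trimethylpent-4-enamide; 3 prop-1-yn-1-ylmagnesium bromide
Product: 4 6,6-dimethyloct-7-en-2-yn-4-one
Conditions: THF, 0 °C; aq. NH4Cl
Reagents that add atoms: none
Why: Weinreb ketone synthesis, in which the chelated tetrahedral adduct stops the alkynyl Grignard addition at the ynone.

Step 3
Reactants: 4 6,6-dimethyloct-7-en-2-yn-4-one
Product: 5 (4R)-6,6-dimethyloct-7-en-2-yn-4-ol
Conditions: RuCl[(R,R)-TsDPEN](p-cymene) (1 mol%), KOH (2 mol%), i-PrOH, rt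
Reagents that add atoms: none
Why: Noyori asymmetric transfer hydrogenation of an alkynyl ketone, in which the (R,R)-catalyst recognises the alkyne as the π-substituent and should give the (R)-propargylic alcohol (future C3′).

Step 4
Reactants: 5 (4R)-6,6-dimethyloct-7-en-2-yn-4-ol
Product: 7 (2Z,4R)-2-iodo-6,6-dimethylocta-2,7-dien-4-ol, via cyclic alkenylalanate 6 (not isolated)
Conditions: NaAlH2(OCH2CH2OMe)2, THF, 0 °C to rt; then I2, −78 to 0 °C
Reagents that add atoms: iodine, [I][I]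
Why: Hydroxyl-directed trans-hydroalumination of the propargylic alcohol puts aluminium on the distal alkyne carbon cis to the carbinol, and iodinolysis with retention gives the (Z)-iodoalkene required for an endocyclic C4′=C5′ bond.

Step 5
Reactants: 7 (2Z,4R)-2-iodo-6,6-dimethylocta-2,7-dien-4-ol
Product: 8 tert-butyl{[(2Z,4R)-2-iodo-6,6-dimethylocta-2,7-dien-4-yl]oxy}dimethylsilane
Conditions: TBSCl, imidazole, DMF, rt
Reagents that add atoms: tert-butyldimethylsilyl chloride, CC(C)(C)[Si](C)(C)Cl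
Why: Standard silylation of the secondary allylic alcohol protects O3′ for the organometallic steps.

Step 6
Reactants: 8 tert-butyl{[(2Z,4R)-2-iodo-6,6-dimethylocta-2,7-dien-4-yl]oxy}dimethylsilane
Product: 10 (4R,5Z)-4-[(tert-butyldimethylsilyl)oxy]-6-iodo-2,2-dimethylhept-5-enal, via vicinal diol 9 (not isolated)
Conditions: OsO4 (2 mol%), NaIO4, 2,6-lutidine, dioxane/H2O, rt
Reagents that add atoms: osmium tetroxide, O=[Os](=O)(=O)=O; sodium periodate, [Na+].[O-]I(=O)(=O)=O
Why: Lemieux–Johnson cleavage, in which the monosubstituted vinyl group is dihydroxylated much faster than the hindered, electron-poor iodoalkene and periodate cleaves the diol to the α-quaternary aldehyde (future C6′).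

Step 7
Reactants: 11 (2E)-3-methylpent-2-en-4-yn-1-ol
Product: 12 tert-butyldimethyl{[(2E)-3-methylpent-2-en-4-yn-1-yl]oxy}silane
Conditions: TBSCl, imidazole, CH2Cl2, 0 °C to rt
Reagents that add atoms: tert-butyldimethylsilyl chloride, CC(C)(C)[Si](C)(C)Cl
Why: Standard silylation of the primary allylic alcohol, needed before hydroboration and zinc chemistry.

Step 8
Reactants: 10 (4R,5Z)-4-[(tert-butyldimethylsilyl)oxy]-6-iodo-2,2-dimethylhept-5-enal; 12 tert-butyldimethyl{[(2E)-3-methylpent-2-en-4-yn-1-yl]oxy}silane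
Product: 15 (2E,4E,6S,9R,10Z)-1,9-bis[(tert-butyldimethylsilyl)oxy]-11-iodo-3,7,7-trimethyldodeca-2,4,10-trien-6-ol, via dienylborane 13 (not isolated), via dienylzinc 14 (not isolated)
Conditions: BH3·SMe2, cyclohexene, toluene, 0 °C (gives Cy2BH); 12, 0 °C to rt; Me2Zn, −78 °C; (−)-MIB (5 mol%); 10, −30 to 0 °C; aq. NH4Cl
Reagents that add atoms: none
Why: Alkyne hydroboration, boron-to-zinc exchange and amino-alcohol-catalysed alkenylzinc addition to the aldehyde give the (E,E)-dienyl carbinol, and the (−)-MIB–zinc catalyst should direct the alkenyl group to the Si face and so set the (6S)-carbinol independently of the remote silyl ether.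

Step 9
Reactants: 15 (2E,4E,6S,9R,10Z)-1,9-bis[(tert-butyldimethylsilyl)oxy]-11-iodo-3,7,7-trimethyldodeca-2,4,10-trien-6-ol
Product: 16 (2E,4E,6S,9R,10Z)-1,9-bis[(tert-butyldimethylsilyl)oxy]-3,7,7-trimethyl-11-(trimethylstannyl)dodeca-2,4,10-trien-6-ol
Conditions: (Me3Sn)2, Pd(PPh3)4 (5 mol%), THF, 65 °C
Reagents that add atoms: hexamethylditin, C[Sn](C)(C)[Sn](C)(C)C
Why: Palladium-catalysed iodine–tin exchange with a distannane proceeds with retention of the (Z)-geometry and tolerates the free dienyl alcohol.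

Step 10
Reactants: 16 (2E,4E,6S,9R,10Z)-1,9-bis[(tert-butyldimethylsilyl)oxy]-3,7,7-trimethyl-11-(trimethylstannyl)dodeca-2,4,10-trien-6-ol; 17 methyl chloroformate
Product: 18 (2E,4E,6S,9R,10Z)-1,9-bis[(tert-butyldimethylsilyl)oxy]-3,7,7-trimethyl-11-(trimethylstannyl)dodeca-2,4,10-trien-6-yl methyl carbonate
Conditions: LiN(SiMe3)2, THF, −78 °C; then 17, −78 to 0 °C
Reagents that add atoms: none
Why: O-acylation of the lithium alkoxide of the hindered carbinol installs the allylic leaving group without acid that could protodestannylate the alkenylstannane.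

Step 11
Reactants: 18 (2E,4E,6S,9R,10Z)-1,9-bis[(tert-butyldimethylsilyl)oxy]-3,7,7-trimethyl-11-(trimethylstannyl)dodeca-2,4,10-trien-6-yl methyl carbonate
Product: 19 tert-butyl{[(2E,4E)-5-[(1R,4R)-4-[(tert-butyldimethylsilyl)oxy]-2,6,6-trimethylcyclohex-2-en-1-yl]-3-methylpenta-2,4-dien-1-yl]oxy}dimethylsilane
Conditions: Pd2(dba)3·CHCl3 (5 mol%), P(2-furyl)3 (20 mol%), DMF, 45 °C, 0.005 M, syringe-pump addition
Reagents that add atoms: none
Why: Zerovalent palladium ionises the allylic carbonate anti to the leaving group, CO2 is lost, the methoxide on palladium triggers intramolecular tin-to-palladium transfer of the (Z)-alkenyl group, and reductive elimination forms C5′–C6′ on the palladium face; the closest known reaction type is the Stille coupling of allylic carbonates with alkenylstannanes, used here intramolecularly. The ε-ring closes in a 6-exo mode with respect to the allyl unit (C5′ attacks the allyl terminus C6′ while C7′=C8′ stays exocyclic), and the (Z)-geometry of the stannane holds C5′ within reach of C6′. C6′ is controlled by the carbinol centre of 18: ionisation with inversion followed by C–C bond formation with retention means overall inversion, so the (6S)-carbonate should give the (6′R)-centre, trans to the untouched (3′R)-silyl ether. The step needs regioselectivity among C6′, C8′ and C10′ of the pentadienyl system, which ring size secures because only attack at C6′ gives an unstrained six-membered ring, and it needs retention of the E-geometry at C7′=C8′, which holds as long as the syn,syn-allyl complex is trapped faster than it isomerises. β-Hydride loss is blocked by the quaternary C1′ and the sp2 C9′, and high dilution suppresses intermolecular coupling.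

Step 12
Reactants: 19 tert-butyl{[(2E,4E)-5-[(1R,4R)-4-[(tert-butyldimethylsilyl)oxy]-2,6,6-trimethylcyclohex-2-en-1-yl]-3-methylpenta-2,4-dien-1-yl]oxy}dimethylsilane
Product: 20 (2E,4E)-5-[(1R,4R)-4-hydroxy-2,6,6-trimethylcyclohex-2-en-1-yl]-3-methylpenta-2,4-dien-1-ol
Conditions: Bu4NF, THF, 0 °C to rt
Reagents that add atoms: none
Why: Fluoride-mediated desilylation removes both silyl ethers from the base-stable C15 diene without touching the stereocentres.

Step 13
Reactants: 20 (2E,4E)-5-[(1R,4R)-4-hydroxy-2,6,6-trimethylcyclohex-2-en-1-yl]-3-methylpenta-2,4-dien-1-ol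
Product: 21 [(2E,4E)-5-[(1R,4R)-4-hydroxy-2,6,6-trimethylcyclohex-2-en-1-yl]-3-methylpenta-2,4-dien-1-yl]triphenylphosphonium bromide
Conditions: PPh3·HBr, MeOH, 0 °C to rt; crystallisation
Reagents that add atoms: triphenylphosphonium bromide, c1ccccc1[PH+](c1ccccc1)c1ccccc1.[Br-]
Why: Acid-mediated phosphonium salt formation, in which the primary dienylic alcohol ionises (pentadienyl cation) far more readily than the isolated ring allylic alcohol and the phosphine is captured at the primary terminus.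

Step 14
Reactants: 21 [(2E,4E)-5-[(1R,4R)-4-hydroxy-2,6,6-trimethylcyclohex-2-en-1-yl]-3-methylpenta-2,4-dien-1-yl]triphenylphosphonium bromide; 22 (2E,4E,6E)-2,7-dimethylocta-2,4,6-trienedial
Product: 24 (2E,4E,6E,8E,10E,12E)-13-[(1R,4R)-4-hydroxy-2,6,6-trimethylcyclohex-2-en-1-yl]-2,7,11-trimethyltrideca-2,4,6,8,10,12-hexaenal, via phosphorus ylide 23 (not isolated)
Conditions: NaOMe (slow addition), 22 (3 equiv), CH2Cl2/MeOH, −20 °C to rt; then I2 (cat.), CH2Cl2, rt
Reagents that add atoms: none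
Why: Wittig olefination of the semi-stabilised ylide with an excess of the symmetrical dialdehyde should give the mono-adduct, and the new C11′=C12′ bond is equilibrated to E with catalytic iodine.

Step 15
Reactants: 24 (2E,4E,6E,8E,10E,12E)-13-[(1R,4R)-4-hydroxy-2,6,6-trimethylcyclohex-2-en-1-yl]-2,7,11-trimethyltrideca-2,4,6,8,10,12-hexaenal
Product: 25 (2E,4E,6E,8E,10E,12E)-13-[(1R,4R)-4-hydroxy-2,6,6-trimethylcyclohex-2-en-1-yl]-2,7,11-trimethyltrideca-2,4,6,8,10,12-hexaen-1-ol
Conditions: NaBH4, EtOH/THF, 0 °C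
Reagents that add atoms: none
Why: Borohydride 1,2-reduction of the polyenal is chemoselective and leaves the polyene untouched.

Step 16
Reactants: 25 (2E,4E,6E,8E,10E,12E)-13-[(1R,4R)-4-hydroxy-2,6,6-trimethylcyclohex-2-en-1-yl]-2,7,11-trimethyltrideca-2,4,6,8,10,12-hexaen-1-ol
Product: 26 [(2E,4E,6E,8E,10E,12E)-13-[(1R,4R)-4-hydroxy-2,6,6-trimethylcyclohex-2-en-1-yl]-2,7,11-trimethyltrideca-2,4,6,8,10,12-hexaen-1-yl]triphenylphosphonium bromide
Conditions: PPh3·HBr, CH2Cl2/MeOH, 0 °C, dark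
Reagents that add atoms: triphenylphosphonium bromide, c1ccccc1[PH+](c1ccccc1)c1ccccc1.[Br-]
Why: Acid-mediated phosphonium salt formation, in which the polyenylic primary alcohol ionises under very mild conditions and is captured by the phosphine at C12, again faster than the ring allylic alcohol.

Step 17
Reactants: 27 (4R,6R)-4-hydroxy-2,2,6-trimethylcyclohexan-1-one
Product: 28 (4R,6R)-4-[(tert-butyldimethylsilyl)oxy]-2,2,6-trimethylcyclohexan-1-one
Conditions: TBSCl, imidazole, DMF, rt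
Reagents that add atoms: tert-butyldimethylsilyl chloride, CC(C)(C)[Si](C)(C)Cl
Why: Standard silylation protects the C3 alcohol, whose (R)-configuration is taken from the starting ketone.

Step 18
Reactants: 28 (4R,6R)-4-[(tert-butyldimethylsilyl)oxy]-2,2,6-trimethylcyclohexan-1-one
Product: 30 (4R)-4-[(tert-butyldimethylsilyl)oxy]-2,6,6-trimethylcyclohex-1-en-1-yl trifluoromethanesulfonate, via potassium enolate 29 (not isolated)
Conditions: KN(SiMe3)2, THF, −78 to −20 °C; then PhNTf2, −78 °C to rt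
Reagents that add atoms: N-phenylbis(trifluoromethanesulfonimide), O=S(=O)(N(c1ccccc1)S(=O)(=O)C(F)(F)F)C(F)(F)F
Why: Enol triflate formation, in which the ketone has a single enolisable position so that O-triflation gives only the tetrasubstituted C5=C6 enol triflate.

Step 19
Reactants: 30 (4R)-4-[(tert-butyldimethylsilyl)oxy]-2,6,6-trimethylcyclohex-1-en-1-yl trifluoromethanesulfonate; 31 bromo(2-ethoxy-2-oxoethyl)zinc
Product: 32 ethyl 2-[(4R)-4-[(tert-butyldimethylsilyl)oxy]-2,6,6-trimethylcyclohex-1-en-1-yl]acetate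
Conditions: Pd(PPh3)4 (5 mol%), THF/DMPU, 65 °C
Reagents that add atoms: none
Why: Negishi-type cross-coupling of the Reformatsky reagent with the enol triflate forms C6–C7 and keeps the double bond in the ring, β,γ to the ester.

Step 20
Reactants: 32 ethyl 2-[(4R)-4-[(tert-butyldimethylsilyl)oxy]-2,6,6-trimethylcyclohex-1-en-1-yl]acetate
Product: 33 2-[(4R)-4-[(tert-butyldimethylsilyl)oxy]-2,6,6-trimethylcyclohex-1-en-1-yl]acetic acid
Conditions: LiOH, THF/MeOH/H2O, rt; then 1 M HCl to pH 4, 0 °C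
Reagents that add atoms: lithium hydroxide, [Li+].[OH-]
Why: Saponification of the unhindered ethyl ester, with careful acidification so that the silyl ether survives.

Step 21
Reactants: 34 3,3-diethoxyprop-1-yne; 17 methyl chloroformate
Product: 36 methyl 4,4-diethoxybut-2-ynoate, via lithium acetylide 35 (not isolated)
Conditions: n-BuLi, THF, −78 °C; then 17, −78 to 0 °C
Reagents that add atoms: none
Why: C-acylation of a lithium acetylide with a chloroformate gives the alkynoate whose ester carbon becomes C19.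

Step 22
Reactants: 36 methyl 4,4-diethoxybut-2-ynoate
Product: 37 methyl (2E)-4,4-diethoxy-2-(tributylstannyl)but-2-enoate
Conditions: Bu3SnH, Pd(PPh3)4 (2 mol%), THF, 0 °C to rt
Reagents that add atoms: tributyltin hydride, CCCC[SnH](CCCC)CCCC
Why: Palladium-catalysed syn-hydrostannation of an alkynoate places tin α to the ester and hydrogen cis to tin, which fixes the C9=C10 geometry (C19 cis to C11).

Step 23
Reactants: 37 methyl (2E)-4,4-diethoxy-2-(tributylstannyl)but-2-enoate
Product: 38 (2E)-4,4-diethoxy-2-(tributylstannyl)but-2-en-1-ol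
Conditions: i-Bu2AlH, CH2Cl2, −78 °C; Rochelle salt work-up
Reagents that add atoms: none
Why: Aluminium hydride 1,2-reduction of the enoate gives the C19 allylic alcohol while the acetal keeps C11 masked and non-acidic work-up spares the stannane.

Step 24
Reactants: 38 (2E)-4,4-diethoxy-2-(tributylstannyl)but-2-en-1-ol; 39 dodecanoyl chloride
Product: 40 (2E)-4,4-diethoxy-2-(tributylstannyl)but-2-en-1-yl dodecanoate
Conditions: pyridine, DMAP (5 mol%), CH2Cl2, 0 °C
Reagents that add atoms: none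
Why: Acylation of the only free hydroxyl installs the laurate at C19 before any other alcohol is unmasked.

Step 25
Reactants: 33 2-[(4R)-4-[(tert-butyldimethylsilyl)oxy]-2,6,6-trimethylcyclohex-1-en-1-yl]acetic acid; 40 (2E)-4,4-diethoxy-2-(tributylstannyl)but-2-en-1-yl dodecanoate
Product: 42 (2E)-2-{2-[(4R)-4-[(tert-butyldimethylsilyl)oxy]-2,6,6-trimethylcyclohex-1-en-1-yl]acetyl}-4,4-diethoxybut-2-en-1-yl dodecanoate, via acid chloride 41 (not isolated)
Conditions: 1-chloro-N,N,2-trimethylprop-1-en-1-amine, CH2Cl2, 0 °C to rt; then 40, Pd2(dba)3·CHCl3 (2.5 mol%), P(2-furyl)3 (10 mol%), toluene, 60 °C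
Reagents that add atoms: none
Why: Neutral acid chloride formation followed by acylative Stille coupling forms C8–C9 with retention of the stannane geometry and gives the β,γ-unsaturated ketone without any base.

Step 26
Reactants: 42 (2E)-2-{2-[(4R)-4-[(tert-butyldimethylsilyl)oxy]-2,6,6-trimethylcyclohex-1-en-1-yl]acetyl}-4,4-diethoxybut-2-en-1-yl dodecanoate
Product: 43 (2E)-2-{2-[(4R)-4-hydroxy-2,6,6-trimethylcyclohex-1-en-1-yl]acetyl}-4-oxobut-2-en-1-yl dodecanoate
Conditions: 48% aq. HF, MeCN/H2O, 0 °C to rt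
Reagents that add atoms: water, O
Why: Aqueous acid hydrolyses the acetal to the enal and cleaves the silyl ether in one operation, and the E-enedicarbonyl is the thermodynamically preferred geometry.

Step 27
Reactants: 26 [(2E,4E,6E,8E,10E,12E)-13-[(1R,4R)-4-hydroxy-2,6,6-trimethylcyclohex-2-en-1-yl]-2,7,11-trimethyltrideca-2,4,6,8,10,12-hexaen-1-yl]triphenylphosphonium bromide; 43 (2E)-2-{2-[(4R)-4-hydroxy-2,6,6-trimethylcyclohex-1-en-1-yl]acetyl}-4-oxobut-2-en-1-yl dodecanoate
Product: 45 (3R,3′R,6′R)-3,3′-dihydroxy-8-oxo-7,8-dihydro-β,ε-caroten-19-yl dodecanoate, via phosphorus ylide 44 (not isolated)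
Conditions: 1,2-epoxybutane, CH2Cl2, 60 °C (sealed), dark; then I2 (cat.), CH2Cl2, rt
Reagents that add atoms: none
Why: Wittig olefination under epoxide conditions, where the epoxide scavenges HBr so that no free base is present, should couple the polyenyl ylide with the aldehyde in preference to the C8 ketone, spare the laurate and both free alcohols, and allow the new C11=C12 bond to be equilibrated to E.

Compound list
1 | methyl 3,3-dimethylpent-4-enoate | COC(=O)CC(C)(C)C=C | starting material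
2 | N-methoxy-N,3,3-trimethylpent-4-enamide | CON(C)C(=O)CC(C)(C)C=C | intermediate
3 | prop-1-yn-1-ylmagnesium bromide | CC#C[Mg]Br | starting material
4 | 6,6-dimethyloct-7-en-2-yn-4-one | CC#CC(=O)CC(C)(C)C=C | intermediate
5 | (4R)-6,6-dimethyloct-7-en-2-yn-4-ol | CC#C[C@H](O)CC(C)(C)C=C | intermediate
6 | sodium cyclic alkenylalanate of 5 (1,2-oxaluminole ate complex, two 2-methoxyethoxy ligands on Al) | [Na+].CC1=C[C@@H](CC(C)(C)C=C)O[Al-]1(OCCOC)OCCOC | intermediate
7 | (2Z,4R)-2-iodo-6,6-dimethylocta-2,7-dien-4-ol | C/C(I)=C/[C@H](O)CC(C)(C)C=C | intermediate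
8 | tert-butyl{[(2Z,4R)-2-iodo-6,6-dimethylocta-2,7-dien-4-yl]oxy}dimethylsilane | C/C(I)=C/[C@H](O[Si](C)(C)C(C)(C)C)CC(C)(C)C=C | intermediate
9 | (5R,6Z)-5-[(tert-butyldimethylsilyl)oxy]-7-iodo-3,3-dimethyloct-6-ene-1,2-diol (C2 epimers) | C/C(I)=C/[C@H](O[Si](C)(C)C(C)(C)C)CC(C)(C)C(O)CO | intermediate
10 | (4R,5Z)-4-[(tert-butyldimethylsilyl)oxy]-6-iodo-2,2-dimethylhept-5-enal | C/C(I)=C/[C@H](O[Si](C)(C)C(C)(C)C)CC(C)(C)C=O | intermediate
11 | (2E)-3-methylpent-2-en-4-yn-1-ol | C#C/C(C)=C/CO | starting material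
12 | tert-butyldimethyl{[(2E)-3-methylpent-2-en-4-yn-1-yl]oxy}silane | C#C/C(C)=C/CO[Si](C)(C)C(C)(C)C | intermediate
13 | tert-butyl{[(2E,4E)-5-(dicyclohexylboranyl)-3-methylpenta-2,4-dien-1-yl]oxy}dimethylsilane | C1CCCCC1B(/C=C/C(C)=C/CO[Si](C)(C)C(C)(C)C)C1CCCCC1 | intermediate
14 | {(1E,3E)-5-[(tert-butyldimethylsilyl)oxy]-3-methylpenta-1,3-dien-1-yl}(methyl)zinc | C[Zn]/C=C/C(C)=C/CO[Si](C)(C)C(C)(C)C | intermediate
15 | (2E,4E,6S,9R,10Z)-1,9-bis[(tert-butyldimethylsilyl)oxy]-11-iodo-3,7,7-trimethyldodeca-2,4,10-trien-6-ol | C/C(I)=C/[C@H](O[Si](C)(C)C(C)(C)C)CC(C)(C)[C@@H](O)/C=C/C(C)=C/CO[Si](C)(C)C(C)(C)C | intermediate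
16 | (2E,4E,6S,9R,10Z)-1,9-bis[(tert-butyldimethylsilyl)oxy]-3,7,7-trimethyl-11-(trimethylstannyl)dodeca-2,4,10-trien-6-ol | C/C(=C/[C@H](O[Si](C)(C)C(C)(C)C)CC(C)(C)[C@@H](O)/C=C/C(C)=C/CO[Si](C)(C)C(C)(C)C)[Sn](C)(C)C | intermediate
17 | methyl chloroformate | COC(=O)Cl | starting material
18 | (2E,4E,6S,9R,10Z)-1,9-bis[(tert-butyldimethylsilyl)oxy]-3,7,7-trimethyl-11-(trimethylstannyl)dodeca-2,4,10-trien-6-yl methyl carbonate | C/C(=C/[C@H](O[Si](C)(C)C(C)(C)C)CC(C)(C)[C@@H](OC(=O)OC)/C=C/C(C)=C/CO[Si](C)(C)C(C)(C)C)[Sn](C)(C)C | intermediate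
19 | tert-butyl{[(2E,4E)-5-[(1R,4R)-4-[(tert-butyldimethylsilyl)oxy]-2,6,6-trimethylcyclohex-2-en-1-yl]-3-methylpenta-2,4-dien-1-yl]oxy}dimethylsilane | CC(C)(C)[Si](C)(C)OC/C=C(C)/C=C/[C@H]1C(C)=C[C@H](O[Si](C)(C)C(C)(C)C)CC1(C)C | intermediate
20 | (2E,4E)-5-[(1R,4R)-4-hydroxy-2,6,6-trimethylcyclohex-2-en-1-yl]-3-methylpenta-2,4-dien-1-ol | OC/C=C(C)/C=C/[C@H]1C(C)=C[C@H](O)CC1(C)C | intermediate
21 | [(2E,4E)-5-[(1R,4R)-4-hydroxy-2,6,6-trimethylcyclohex-2-en-1-yl]-3-methylpenta-2,4-dien-1-yl]triphenylphosphonium bromide | [Br-].c1ccccc1[P+](c1ccccc1)(c1ccccc1)C/C=C(C)/C=C/[C@H]1C(C)=C[C@H](O)CC1(C)C | intermediate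
22 | (2E,4E,6E)-2,7-dimethylocta-2,4,6-trienedial | O=C/C(C)=C/C=C/C=C(C)/C=O | starting material
23 | phosphorus ylide of 21 | c1ccccc1P(c1ccccc1)(c1ccccc1)=C/C=C(C)/C=C/[C@H]1C(C)=C[C@H](O)CC1(C)C | intermediate
24 | (2E,4E,6E,8E,10E,12E)-13-[(1R,4R)-4-hydroxy-2,6,6-trimethylcyclohex-2-en-1-yl]-2,7,11-trimethyltrideca-2,4,6,8,10,12-hexaenal | O=C/C(C)=C/C=C/C=C(C)/C=C/C=C(C)/C=C/[C@H]1C(C)=C[C@H](O)CC1(C)C | intermediate
25 | (2E,4E,6E,8E,10E,12E)-13-[(1R,4R)-4-hydroxy-2,6,6-trimethylcyclohex-2-en-1-yl]-2,7,11-trimethyltrideca-2,4,6,8,10,12-hexaen-1-ol | OC/C(C)=C/C=C/C=C(C)/C=C/C=C(C)/C=C/[C@H]1C(C)=C[C@H](O)CC1(C)C | intermediate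
26 | [(2E,4E,6E,8E,10E,12E)-13-[(1R,4R)-4-hydroxy-2,6,6-trimethylcyclohex-2-en-1-yl]-2,7,11-trimethyltrideca-2,4,6,8,10,12-hexaen-1-yl]triphenylphosphonium bromide | [Br-].c1ccccc1[P+](c1ccccc1)(c1ccccc1)C/C(C)=C/C=C/C=C(C)/C=C/C=C(C)/C=C/[C@H]1C(C)=C[C@H](O)CC1(C)C | intermediate
27 | (4R,6R)-4-hydroxy-2,2,6-trimethylcyclohexan-1-one | O=C1C(C)(C)C[C@H](O)C[C@H]1C | starting material
28 | (4R,6R)-4-[(tert-butyldimethylsilyl)oxy]-2,2,6-trimethylcyclohexan-1-one | O=C1C(C)(C)C[C@H](O[Si](C)(C)C(C)(C)C)C[C@H]1C | intermediate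
29 | potassium (4R)-4-[(tert-butyldimethylsilyl)oxy]-2,6,6-trimethylcyclohex-1-en-1-olate | [K+].[O-]C1=C(C)C[C@@H](O[Si](C)(C)C(C)(C)C)CC1(C)C | intermediate
30 | (4R)-4-[(tert-butyldimethylsilyl)oxy]-2,6,6-trimethylcyclohex-1-en-1-yl trifluoromethanesulfonate | FC(F)(F)S(=O)(=O)OC1=C(C)C[C@@H](O[Si](C)(C)C(C)(C)C)CC1(C)C | intermediate
31 | bromo(2-ethoxy-2-oxoethyl)zinc | CCOC(=O)C[Zn]Br | starting material
32 | ethyl 2-[(4R)-4-[(tert-butyldimethylsilyl)oxy]-2,6,6-trimethylcyclohex-1-en-1-yl]acetate | CCOC(=O)CC1=C(C)C[C@@H](O[Si](C)(C)C(C)(C)C)CC1(C)C | intermediate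
33 | 2-[(4R)-4-[(tert-butyldimethylsilyl)oxy]-2,6,6-trimethylcyclohex-1-en-1-yl]acetic acid | OC(=O)CC1=C(C)C[C@@H](O[Si](C)(C)C(C)(C)C)CC1(C)C | intermediate
34 | 3,3-diethoxyprop-1-yne | C#CC(OCC)OCC | starting material
35 | (3,3-diethoxyprop-1-yn-1-yl)lithium | [Li]C#CC(OCC)OCC | intermediate
36 | methyl 4,4-diethoxybut-2-ynoate | COC(=O)C#CC(OCC)OCC | intermediate
37 | methyl (2E)-4,4-diethoxy-2-(tributylstannyl)but-2-enoate | COC(=O)/C(=C\C(OCC)OCC)[Sn](CCCC)(CCCC)CCCC | intermediate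
38 | (2E)-4,4-diethoxy-2-(tributylstannyl)but-2-en-1-ol | OC/C(=C\C(OCC)OCC)[Sn](CCCC)(CCCC)CCCC | intermediate
39 | dodecanoyl chloride | CCCCCCCCCCCC(=O)Cl | starting material
40 | (2E)-4,4-diethoxy-2-(tributylstannyl)but-2-en-1-yl dodecanoate | CCCCCCCCCCCC(=O)OC/C(=C\C(OCC)OCC)[Sn](CCCC)(CCCC)CCCC | intermediate
41 | 2-[(4R)-4-[(tert-butyldimethylsilyl)oxy]-2,6,6-trimethylcyclohex-1-en-1-yl]acetyl chloride | ClC(=O)CC1=C(C)C[C@@H](O[Si](C)(C)C(C)(C)C)CC1(C)C | intermediate
42 | (2E)-2-{2-[(4R)-4-[(tert-butyldimethylsilyl)oxy]-2,6,6-trimethylcyclohex-1-en-1-yl]acetyl}-4,4-diethoxybut-2-en-1-yl dodecanoate | CCCCCCCCCCCC(=O)OC/C(=C\C(OCC)OCC)C(=O)CC1=C(C)C[C@@H](O[Si](C)(C)C(C)(C)C)CC1(C)C | intermediate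
43 | (2E)-2-{2-[(4R)-4-hydroxy-2,6,6-trimethylcyclohex-1-en-1-yl]acetyl}-4-oxobut-2-en-1-yl dodecanoate | CCCCCCCCCCCC(=O)OC/C(=C\C=O)C(=O)CC1=C(C)C[C@@H](O)CC1(C)C | intermediate
44 | phosphorus ylide of 26 | c1ccccc1P(c1ccccc1)(c1ccccc1)=C/C(C)=C/C=C/C=C(C)/C=C/C=C(C)/C=C/[C@H]1C(C)=C[C@H](O)CC1(C)C | intermediate
45 | (3R,3′R,6′R)-3,3′-dihydroxy-8-oxo-7,8-dihydro-β,ε-caroten-19-yl dodecanoate | CCCCCCCCCCCC(=O)OC\C(=C/C=C/C(C)=C/C=C/C=C(C)/C=C/C=C(C)/C=C/[C@H]1C(C)=C[C@H](O)CC1(C)C)C(=O)CC1=C(C)C[C@@H](O)CC1(C)C | target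

Total step count: 27. Longest linear sequence: 16 steps (steps 1–6, 8–16 and 27).

Steps most likely to fail

1. Step 11. Tin-to-palladium transfer from the hindered trisubstituted alkenylstannane may be slower than decarboxylative methyl ether formation, protodestannylation, or syn–anti isomerisation of the allyl complex, which would erode the C6′ configuration and the E-geometry. The fallback reverses the roles of the two termini. It sets out from iodo alcohol 15, which is acylated (LiN(SiMe3)2, then 17) to the iodo dienyl carbonate F1. Copper-catalysed γ-selective borylation of F1 (CuCl, Xantphos, KOt-Bu, B2pin2, THF) with anti-SN2′ transfer of chirality should give the (4S)-allylic boronate F2. Intramolecular γ-selective Suzuki–Miyaura coupling of F2 with its own alkenyl iodide (Pd2(dba)3, PPh3, KOH, THF/H2O; syn-SE2′ transmetalation puts palladium on C6′, then reductive elimination) comes back to the route at 19.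

2. Step 27. The ylide or liberated phosphine may add to the doubly activated C9=C10 bond with SN2′-type loss of laurate, C7 may enolise, and Z-to-E equilibration at C11=C12 may stay incomplete. The fallback moves the last C–C bond formation to C8–C9. It sets out from stannane 40, whose acetal is hydrolysed (oxalic acid on silica gel, wet CH2Cl2) to the stannyl enal F3. Wittig reaction of F3 with ylide 44 (from 26, 1,2-epoxybutane) gives the polyenyl stannane F4. Acylative Stille coupling of F4 with acid chloride 41 gives the mono-silyl ether F5, and HF·pyridine in THF/pyridine comes back to the route at 45.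

3. Step 25. Transmetalation of the α-branched stannane may be slow, the β,γ-unsaturated acid chloride may form a ketene or suffer double-bond migration, and adventitious HCl may protodestannylate 40. The fallback replaces acylation by carbonyl addition and oxidation. It sets out from 40, which is iododestannylated (I2, CH2Cl2, 0 °C) to the alkenyl iodide F6, and from ester 32, which is reduced (i-Bu2AlH, CH2Cl2, −78 °C) to the aldehyde F7. Nozaki–Hiyama–Kishi coupling of F6 with F7 (CrCl2, NiCl2 cat., DMSO) gives the allylic alcohol F8 as C8 epimers, and Dess–Martin oxidation comes back to the route at 42.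

Further compounds
F1 | step 11 | (2E,4E,6S,9R,10Z)-1,9-bis[(tert-butyldimethylsilyl)oxy]-11-iodo-3,7,7-trimethyldodeca-2,4,10-trien-6-yl methyl carbonate | C/C(I)=C/[C@H](O[Si](C)(C)C(C)(C)C)CC(C)(C)[C@@H](OC(=O)OC)/C=C/C(C)=C/CO[Si](C)(C)C(C)(C)C
F2 | step 11 | tert-butyl{[(2E,4S,5E,9R,10Z)-9-[(tert-butyldimethylsilyl)oxy]-11-iodo-3,7,7-trimethyl-4-(4,4,5,5-tetramethyl-1,3,2-dioxaborolan-2-yl)dodeca-2,5,10-trien-1-yl]oxy}dimethylsilane | C/C(I)=C/[C@H](O[Si](C)(C)C(C)(C)C)CC(C)(C)/C=C/[C@H](B1OC(C)(C)C(C)(C)O1)/C(C)=C/CO[Si](C)(C)C(C)(C)C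
F3 | step 27 | (2E)-4-oxo-2-(tributylstannyl)but-2-en-1-yl dodecanoate | CCCCCCCCCCCC(=O)OC/C(=C\C=O)[Sn](CCCC)(CCCC)CCCC
F4 | step 27 | (2E,4E,6E,8E,10E,12E,14E,16E)-17-[(1R,4R)-4-hydroxy-2,6,6-trimethylcyclohex-2-en-1-yl]-6,11,15-trimethyl-2-(tributylstannyl)heptadeca-2,4,6,8,10,12,14,16-octaen-1-yl dodecanoate | CCCCCCCCCCCC(=O)OC\C(=C/C=C/C(C)=C/C=C/C=C(C)/C=C/C=C(C)/C=C/[C@H]1C(C)=C[C@H](O)CC1(C)C)[Sn](CCCC)(CCCC)CCCC
F5 | step 27 | (3R,3′R,6′R)-3-[(tert-butyldimethylsilyl)oxy]-3′-hydroxy-8-oxo-7,8-dihydro-β,ε-caroten-19-yl dodecanoate | CCCCCCCCCCCC(=O)OC\C(=C/C=C/C(C)=C/C=C/C=C(C)/C=C/C=C(C)/C=C/[C@H]1C(C)=C[C@H](O)CC1(C)C)C(=O)CC1=C(C)C[C@@H](O[Si](C)(C)C(C)(C)C)CC1(C)C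
F6 | step 25 | (2E)-4,4-diethoxy-2-iodobut-2-en-1-yl dodecanoate | CCCCCCCCCCCC(=O)OC/C(I)=C\C(OCC)OCC
F7 | step 25 | 2-[(4R)-4-[(tert-butyldimethylsilyl)oxy]-2,6,6-trimethylcyclohex-1-en-1-yl]acetaldehyde | O=CCC1=C(C)C[C@@H](O[Si](C)(C)C(C)(C)C)CC1(C)C
F8 | step 25 | (2E)-2-{2-[(4R)-4-[(tert-butyldimethylsilyl)oxy]-2,6,6-trimethylcyclohex-1-en-1-yl]-1-hydroxyethyl}-4,4-diethoxybut-2-en-1-yl dodecanoate (carbinol epimers) | CCCCCCCCCCCC(=O)OC/C(=C\C(OCC)OCC)C(O)CC1=C(C)C[C@@H](O[Si](C)(C)C(C)(C)C)CC1(C)C
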